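## Structural features

The target is a flavanone: a chroman-4-one in which the benzo ring A and the dihydropyranone ring C share the C4a–C8a bond, with the 2,4-dihydroxyphenyl ring B attached to C2 by a single bond. Ring A carries hydrogen at C5, a 3-methylbut-2-enyl (prenyl) group at C6, a hydroxyl at C7 and a second prenyl group at C8; there is no oxygen at C5. The only stereocentre is C2 (S), a benzylic ether carbon between O1 and the C3 methylene, so no stereocentres stand next to each other and no relative configuration has to be controlled. C2 is configurationally fragile: base opens ring C by retro-oxa-Michael reaction to the chalcone, and acid can ionise the C2–O1 bond with help from the ortho and para oxygens of ring B. The two trisubstituted alkenes sit ortho to the C7 phenol; under acid they cyclise to chromanes or add HX, and they rule out hydrogenolysis and most oxidants. The real difficulty is placing two prenyl groups regiospecifically on ring A, which direct C-prenylation of a resorcinol ketone does not do cleanly, while keeping C2 intact. The plan uses the fact that ring A shares only C4a–C8a with ring C: carbons C5 to C8, bearing H, prenyl, OH and prenyl, correspond atom for atom to a 1-methoxy-3-siloxybuta-1,3-diene that carries both prenyl groups, so ring A can be grown onto an enantiopure ring C in which C2 is already set.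

## Logic of the disconnections

17 ⇒ 16. The two aryl O–Si bonds of ring B are cut. This masks the 2'- and 4'-phenols, whose phenoxides would trigger ring opening at C2, through all earlier steps. The forward step must free them without base strong enough to open ring C and without acid that would add the C7 phenol to a prenyl group.

16 ⇒ 6 + 13. The C4a–C5 and C8–C8a bonds are cut, which removes ring A as a four-carbon diene. The whole substitution pattern of ring A is then encoded in an acyclic compound, and the stereocentre stays in a small pyranone. The forward step needs a regioselective cycloaddition to an electron-rich, α-brominated vinylogous ester, followed by loss of methanol and HBr under conditions that leave C2–O1 alone.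

6 ⇒ 5. The C5–Br bond (pyranone numbering) is cut, so the activating and leaving group is introduced after the stereocentre. The forward step must brominate C5 in preference to the oxygenated ring B and must not enolise C3.

5 ⇒ 2 + 3. The C2–C3 and O1–C6 bonds of the pyranone are cut. Ring C and the only stereocentre then come from an aldehyde and a commercial diene in one catalytic operation. The forward step needs facial control on a hindered, electron-rich aldehyde and an acid stage mild enough for the benzylic C–O bond.

2 ⇒ 1. The two O–Si bonds are cut, leading back to a commercial aldehyde. The forward step must silylate the chelated 2-hydroxyl as well as the 4-hydroxyl.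

13 ⇒ 12. The enol O–Si bond is cut. The forward step must enolise the only α-methylene, give the Z enol ether (prenyl chain outside the diene) and stay non-acidic.

12 ⇒ 11. The O–CH3 bond is cut. The forward step must methylate oxygen and not carbon, and give the E enol ether.

11 ⇒ 10. The bond between C5 of the ketone and the formyl carbon is cut. Because 10 is symmetric, formylation can give only one regioisomer.

10 ⇒ 9 ⇒ 7 + 8. First the two C–CO2Me bonds are cut, then the two C–CH2 bonds to the prenyl groups. The ester groups make both α-positions acidic enough for carbonate-mediated alkylation and guarantee a symmetric 2,4-dialkylation pattern. The forward steps need the second prenyl group to go to C4 and not to C2, and a decarboxylation that is neutral towards the alkenes.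

## Other disconnections considered

Alternative 1: The cut goes through ring A at C8a–C8, C7–C6 and C8a–C4a, with C5–C6 arising from a Wolff shift; rings B and C are left for later. In the forward direction, irradiation of diazo ketone A2 would give a ketene bearing a vinyl and a prenyl group. Its [2+2] addition to siloxyalkyne A3, electrocyclic opening of the cyclobutenone and 6π closure (Danheiser benzannulation) would give A1, a 2,4-diprenylresorcinol with the C7 oxygen silylated and the free hydroxyl as the future O1.
- In its favour: the connectivity of A2 and A3 fixes the whole pattern of ring A, including the differentiation of its two oxygens. The reaction type is established, and on this point the alternative is better than the chosen plan, whose key step has no direct precedent. On the structure of ring A the two plans are equal, since both avoid electrophilic prenylation.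
- Against it here: A1 still lacks C2, C3, C4 and ring B. It would need C-acylation at C4a (acidic conditions next to an ortho-prenyl phenol), condensation with 2 and an enantioselective oxa-Michael closure. That closure is reversible, so C2 would be formed last and under the least reliable control, whereas the chosen plan sets it first. Mechanistically, the carbene from A2 has a prenyl alkene within reach, so cyclopropanation competes with the Wolff shift, and the ketene can add to the same alkene.
- Step economy: A2 and A3 would each need about three steps, so the total would be roughly twelve against ten.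

Alternative 2: The cut is made at the two C1''–C2'' bonds of the prenyl groups on an otherwise complete flavanone. In the forward direction, heating bis-Mannich base A5 would expel its amine to give an ortho-quinone methide at one arm. The boronate formed between the C7 phenol and alkenylboronic acid A6 would deliver the 2-methylpropenyl group to the exocyclic methylene, and the sequence would repeat at the second arm to give A4.
- In its favour: the prenyl groups arrive last, so no earlier step has to tolerate them, and aminomethylation is directed ortho to the C7 hydroxyl. Ring A would come from a commercial resorcinol ketone, so in step economy this alternative is better (roughly seven or eight steps), and each reaction type is known.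
- Against it here: the C7 hydroxyl is para to the C4 carbonyl, so ring A is electron-poor, which disfavours both the double Mannich reaction and quinone methide formation. The Mannich step and the key step both combine an amine with heat, the conditions under which a flavanone equilibrates with its chalcone, so the C2 configuration already present in A5 would be at risk twice. The methoxymethyl ethers of A4 need acid for removal, the one condition the ortho-prenyl phenol tolerates least.
- Comparison: the chosen plan keeps ring C away from amines and ends with buffered fluoride, so it is better on stereochemical integrity. The alternative would also need its own asymmetric flavanone synthesis to reach A5.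

Alternative 3: The cut removes ring C at C3–C4 and O1–C2 and divides the target into ring A salicylaldehyde A8 and ring B vinylphenol A9. In the forward direction, A8 with an orthoformate and a chiral phosphoric acid would give a methoxy-substituted ortho-quinone methide. This would add A9 in an inverse-demand [4+2] cycloaddition to give A7, with the free 2'-hydroxyl of A9 as the handle for the catalyst.
- In its favour: it is the most convergent plan, since two arenes are joined, ring C is closed and C2 is set in one catalytic step. In convergency it is better than the chosen plan, and its reaction type is known.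
- Against it here: A7 has a methyl ether at C4, not a ketone, so hydrolysis and oxidation would add two steps on a substrate with two prenyl groups and electron-rich arenes. A8 requires regioselective double C-prenylation of a resorcinol aldehyde, which is the very problem the chosen plan avoids. The free 2-hydroxyl of A8 sits ortho to a prenyl group under Brønsted acid, which invites chromane formation. C4 is set and then destroyed.
- Step economy: A8 (about four or five steps), A9 (two or three), the key step, two steps for the oxidation level and the deprotection come to roughly eleven or twelve, no shorter than the chosen plan.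

Key step: step 9

Assumption: the titanium complex of (S)-BINOL is taken to direct the diene to the Si face of aldehyde 2, the sense it shows in related aldehyde additions; if the opposite face is attacked, (R)-BINOL is used and nothing else changes.

## Route

Step 1
Reactants: 1 2,4-dihydroxybenzaldehyde
Product: 2 2,4-bis(tert-butyldimethylsilyloxy)benzaldehyde
Conditions: TBSCl (2.5 equiv), imidazole (5 equiv), DMF, rt
Reagents that add atoms: tert-butyldimethylsilyl chloride, CC(C)(C)[Si](C)(C)Cl
Why: Silyl ether formation at both phenols; the chelated 2-hydroxyl reacts more slowly, hence the excess of reagent. The silyl ethers keep ring B free of phenoxide chemistry until the end and come off with fluoride.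

Step 2
Reactants: 2 2,4-bis(tert-butyldimethylsilyloxy)benzaldehyde; 3 (E)-1-methoxy-3-(trimethylsilyloxy)buta-1,3-diene
Product: 5 (2S)-2-[2,4-bis(tert-butyldimethylsilyloxy)phenyl]-2,3-dihydro-4H-pyran-4-one, via Mukaiyama aldol adduct 4 (not isolated)
Conditions: (S)-BINOL (20 mol %), Ti(OiPr)4 (20 mol %), 4 Å MS, Et2O, −20 °C; then TFA (cat.), CH2Cl2, 0 °C
Reagents that add atoms: none
Why: Catalytic asymmetric Mukaiyama aldol addition of the siloxydiene terminus to the aldehyde, then acid-induced oxa-Michael closure with loss of methanol (formal hetero-Diels–Alder reaction). C2 is set in the aldol event by the chiral titanium BINOLate, which should expose the Si face of the aldehyde and so give the S configuration; the ring closure does not touch it.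

Step 3
Reactants: 5 (2S)-2-[2,4-bis(tert-butyldimethylsilyloxy)phenyl]-2,3-dihydro-4H-pyran-4-one
Product: 6 (2S)-5-bromo-2-[2,4-bis(tert-butyldimethylsilyloxy)phenyl]-2,3-dihydro-4H-pyran-4-one
Conditions: NBS (1.05 equiv), CH2Cl2, 0 °C, dark
Reagents that add atoms: N-bromosuccinimide, O=C1CCC(=O)N1Br
Why: Electrophilic α-bromination of the vinylogous ester: bromine adds to C5, and the oxocarbenium ion at C6 loses the C5 proton (addition–elimination). Silyl aryl ethers are weaker and bulkier donors than the ring enol ether, so in an apolar solvent at low temperature C5 should react first; no base is present that could enolise C3.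

Step 4
Reactants: 7 dimethyl 3-oxopentanedioate; 8 1-bromo-3-methylbut-2-ene (2 equiv)
Product: 9 dimethyl 2,4-bis(3-methylbut-2-enyl)-3-oxopentanedioate
Conditions: K2CO3 (2.5 equiv), acetone, rt to 50 °C
Reagents that add atoms: none
Why: Twofold C-alkylation of a doubly activated ketodiester under carbonate conditions (active-methylene alkylation). After the first prenylation the unsubstituted C4 methylene is more acidic and less hindered than C2–H, so the second group should go to C4; the diastereomers do not matter because both stereocentres disappear in step 5.

Step 5
Reactants: 9 dimethyl 2,4-bis(3-methylbut-2-enyl)-3-oxopentanedioate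
Product: 10 2,10-dimethylundeca-2,9-dien-6-one
Conditions: LiCl (3 equiv), H2O (4 equiv), DMSO, 140 °C
Reagents that add atoms: none
Why: Krapcho dealkoxycarbonylation: chloride demethylates each β-keto ester, the carboxylate loses CO2 and water protonates the enolate. The neutral medium spares the acid-sensitive trisubstituted alkenes.

Step 6
Reactants: 10 2,10-dimethylundeca-2,9-dien-6-one
Product: 11 (5Z)-5-(hydroxymethylidene)-2,10-dimethylundeca-2,9-dien-6-one
Conditions: NaH (1.5 equiv), HCO2Et (3 equiv), EtOH (cat.), THF, 0 °C to rt; AcOH
Reagents that add atoms: ethyl formate, CCOC=O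
Why: Crossed Claisen condensation of the ketone enolate with ethyl formate, driven by formation of the stabilised enolate of the β-keto aldehyde. The ketone is symmetric, so only one regioisomer can form, and the enolate salt resists a second formylation.

Step 7
Reactants: 11 (5Z)-5-(hydroxymethylidene)-2,10-dimethylundeca-2,9-dien-6-one
Product: 12 (5E)-5-(methoxymethylidene)-2,10-dimethylundeca-2,9-dien-6-one
Conditions: Me2SO4 (1.2 equiv), K2CO3 (1.5 equiv), acetone, reflux
Reagents that add atoms: dimethyl sulfate, COS(=O)(=O)OC
Why: O-Alkylation of the potassium enolate with a hard methylating agent (enol ether formation), which favours oxygen over the substituted α-carbon. The E isomer, with methoxy anti to the carbonyl, is the more stable and should predominate.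

Step 8
Reactants: 12 (5E)-5-(methoxymethylidene)-2,10-dimethylundeca-2,9-dien-6-one
Product: 13 (1E,3Z)-1-methoxy-2,4-bis(3-methylbut-2-enyl)-3-(trimethylsilyloxy)buta-1,3-diene
Conditions: TMSOTf (1.2 equiv), Et3N (2 equiv), Et2O, −10 °C
Reagents that add atoms: trimethylsilyl trifluoromethanesulfonate, C[Si](C)(C)OS(=O)(=O)C(F)(F)F
Why: Soft enolisation and O-silylation of the ketone at its only α-methylene (silyl enol ether formation). Amine-mediated silylation of ketones of this kind gives mainly the Z enol ether, which places the prenyl chain outside the diene, and the excess amine keeps the medium non-acidic.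

Step 9
Reactants: 6 (2S)-5-bromo-2-[2,4-bis(tert-butyldimethylsilyloxy)phenyl]-2,3-dihydro-4H-pyran-4-one; 13 (1E,3Z)-1-methoxy-2,4-bis(3-methylbut-2-enyl)-3-(trimethylsilyloxy)buta-1,3-diene
Product: 16 (2S)-2-[2,4-bis(tert-butyldimethylsilyloxy)phenyl]-7-hydroxy-6,8-bis(3-methylbut-2-enyl)chroman-4-one, via cis-fused cycloadduct 14 (not isolated), via bromo enone 15 (not isolated)
Conditions: 13 (2.5 equiv), 2,6-di-tert-butyl-4-methylpyridine (0.2 equiv), PhMe, 110 °C, sealed tube; then PPTS (0.3 equiv), MeOH–CH2Cl2, 0 °C; then Et3N (3 equiv), CH2Cl2, 0 °C to rt
Reagents that add atoms: none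
Why: Proposed new method: a thermal, concerted but asynchronous [4+2] cycloaddition in which the silyl enol ether terminus of 13 (future C8) bonds to the oxygen-bearing β-carbon C6 of 6 (future C8a) and the methoxy-bearing terminus (future C5) bonds to the brominated α-carbon C5 of 6 (future C4a); the closest known reaction types are Diels–Alder and aromatisation sequences of 1-alkoxy-3-siloxydienes with 2-bromocycloalkenones and with 3-cyano-, 3-acyl- and 3-sulfinylchromones. Ring A is closed by cycloaddition across the C=C bond of the pyranone, so that it shares only C4a–C8a with ring C, and the first product is the cis-fused adduct 14. Mild acid methanolysis then cleaves the silyl enol ether and expels the C5 methoxy group by β-elimination to give bromo enone 15. Because H-8a and bromine are cis in 15, a direct anti elimination is not available; triethylamine enolises the C7 ketone, and HBr should then be lost either from the cyclohexadienol by ionisation of the allylic tertiary bromide or after reversible opening and reclosure of the O1–C8a bond, which never touches C2–O1, and the C7 phenol results. No new stereocentre survives, since C4a, C5, C8 and C8a all become sp2, so neither facial nor endo/exo selectivity matters, and C2 is carried through because it lies outside the reacting π system and neither strong base nor Lewis acid is used. The selectivity that is needed is regiochemical and rests on matched polarity: the largest HOMO coefficient of 13 is at the enol ether terminus and the largest LUMO coefficient of 6 is at its β-carbon, while both terminal substituents of the (1E,3Z)-diene point outward so that the s-cis conformer is accessible. Bromine lowers the LUMO of the otherwise electron-rich vinylogous ester and is the leaving group that brings ring A to the aromatic oxidation level, and the hindered pyridine protects the diene from acid-catalysed hydrolysis during heating.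

Step 10
Reactants: 16 (2S)-2-[2,4-bis(tert-butyldimethylsilyloxy)phenyl]-7-hydroxy-6,8-bis(3-methylbut-2-enyl)chroman-4-one
Product: 17 (2S)-2-(2,4-dihydroxyphenyl)-7-hydroxy-6,8-bis(3-methylbut-2-enyl)chroman-4-one
Conditions: TBAF (2.5 equiv), AcOH (2.5 equiv), THF, 0 °C
Reagents that add atoms: none
Why: Fluoride-induced cleavage of the two aryl silyl ethers. Acetic acid protonates each phenoxide as it forms, so neither retro-oxa-Michael opening of ring C nor quinone methide formation at C2 is triggered, and no strong acid is present that could add the C7 phenol to a prenyl group.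

## Compound list

1 | 2,4-dihydroxybenzaldehyde | O=Cc1ccc(O)cc1O | starting material
2 | 2,4-bis(tert-butyldimethylsilyloxy)benzaldehyde | O=Cc1ccc(O[Si](C)(C)C(C)(C)C)cc1O[Si](C)(C)C(C)(C)C | intermediate
3 | (E)-1-methoxy-3-(trimethylsilyloxy)buta-1,3-diene | CO/C=C/C(=C)O[Si](C)(C)C | starting material
4 | (1E,5S)-5-[2,4-bis(tert-butyldimethylsilyloxy)phenyl]-1-methoxy-5-(trimethylsilyloxy)pent-1-en-3-one | CO/C=C/C(=O)C[C@H](O[Si](C)(C)C)c1ccc(O[Si](C)(C)C(C)(C)C)cc1O[Si](C)(C)C(C)(C)C | intermediate
5 | (2S)-2-[2,4-bis(tert-butyldimethylsilyloxy)phenyl]-2,3-dihydro-4H-pyran-4-one | O=C1C=CO[C@H](c2ccc(O[Si](C)(C)C(C)(C)C)cc2O[Si](C)(C)C(C)(C)C)C1 | intermediate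
6 | (2S)-5-bromo-2-[2,4-bis(tert-butyldimethylsilyloxy)phenyl]-2,3-dihydro-4H-pyran-4-one | BrC1=CO[C@H](c2ccc(O[Si](C)(C)C(C)(C)C)cc2O[Si](C)(C)C(C)(C)C)CC1=O | intermediate
7 | dimethyl 3-oxopentanedioate | COC(=O)CC(=O)CC(=O)OC | starting material
8 | 1-bromo-3-methylbut-2-ene | CC(C)=CCBr | starting material
9 | dimethyl 2,4-bis(3-methylbut-2-enyl)-3-oxopentanedioate (mixture of diastereomers) | COC(=O)C(CC=C(C)C)C(=O)C(CC=C(C)C)C(=O)OC | intermediate
10 | 2,10-dimethylundeca-2,9-dien-6-one | CC(C)=CCCC(=O)CCC=C(C)C | intermediate
11 | (5Z)-5-(hydroxymethylidene)-2,10-dimethylundeca-2,9-dien-6-one (chelated enol of the β-keto aldehyde) | O/C=C(CC=C(C)C)\C(=O)CCC=C(C)C | intermediate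
12 | (5E)-5-(methoxymethylidene)-2,10-dimethylundeca-2,9-dien-6-one | CO/C=C(CC=C(C)C)/C(=O)CCC=C(C)C | intermediate
13 | (1E,3Z)-1-methoxy-2,4-bis(3-methylbut-2-enyl)-3-(trimethylsilyloxy)buta-1,3-diene | CO/C=C(CC=C(C)C)/C(O[Si](C)(C)C)=C/CC=C(C)C | intermediate
14 | (2S)-4a-bromo-2-[2,4-bis(tert-butyldimethylsilyloxy)phenyl]-5-methoxy-6,8-bis(3-methylbut-2-enyl)-7-(trimethylsilyloxy)-2,3,4a,5,8,8a-hexahydro-4H-chromen-4-one (cis ring fusion; mixture at C4a, C5, C8 and C8a) | COC1C(CC=C(C)C)=C(O[Si](C)(C)C)C(CC=C(C)C)C2O[C@H](c3ccc(O[Si](C)(C)C(C)(C)C)cc3O[Si](C)(C)C(C)(C)C)CC(=O)C12Br | intermediate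
15 | (2S)-4a-bromo-2-[2,4-bis(tert-butyldimethylsilyloxy)phenyl]-6,8-bis(3-methylbut-2-enyl)-2,3,8,8a-tetrahydro-4H-chromene-4,7(4aH)-dione (cis ring fusion; mixture at C4a, C8 and C8a) | CC(C)=CCC1=CC2(Br)C(=O)C[C@@H](c3ccc(O[Si](C)(C)C(C)(C)C)cc3O[Si](C)(C)C(C)(C)C)OC2C(CC=C(C)C)C1=O | intermediate
16 | (2S)-2-[2,4-bis(tert-butyldimethylsilyloxy)phenyl]-7-hydroxy-6,8-bis(3-methylbut-2-enyl)chroman-4-one | CC(C)=CCc1cc2c(c(CC=C(C)C)c1O)O[C@H](c1ccc(O[Si](C)(C)C(C)(C)C)cc1O[Si](C)(C)C(C)(C)C)CC2=O | intermediate
17 | (2S)-2-(2,4-dihydroxyphenyl)-7-hydroxy-6,8-bis(3-methylbut-2-enyl)chroman-4-one | CC(C)=CCc1cc2c(c(CC=C(C)C)c1O)O[C@H](c1ccc(O)cc1O)CC2=O | target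

## Step count and least certain steps

Total: 10 steps. Longest linear sequence: 7 steps (steps 4, 5, 6, 7, 8, 9 and 10, from 7 and 8). The aryl branch from 1 has 5 steps (1, 2, 3, 9 and 10).

Step 9 (key step, the one proposed as a new method). Three processes may defeat it.
- The cycloaddition may be too slow, because the ring oxygen deactivates the enone and the diene is tetrasubstituted, so that thermal decay or hydrolysis of the diene wins.
- The dehydrobromination may stall, because H-8a and bromine are cis.
- Under the amine, the C7 enolate may expel O1 irreversibly with loss of bromine.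

The fallback uses known chemistry: sulfoxide activation and thermal syn-elimination, the reaction type established for 3-sulfinylchromones with alkoxy siloxy dienes. It sets out from 5. Sulfenylation at C5 with 4-methylbenzenesulfenyl chloride (CH2Cl2, −78 °C, then Et3N) should give (2S)-2-[2,4-bis(tert-butyldimethylsilyloxy)phenyl]-5-(4-methylphenylsulfanyl)-2,3-dihydro-4H-pyran-4-one F1. Oxidation with mCPBA (1 equiv, −78 °C) should give (2S)-2-[2,4-bis(tert-butyldimethylsilyloxy)phenyl]-5-(4-methylphenylsulfinyl)-2,3-dihydro-4H-pyran-4-one F2 as a mixture at sulfur. Heated with 13 in toluene at 90 °C over NaHCO3, F2 should undergo the same cycloaddition with a stronger acceptor. In the adduct the sulfinyl group and H-8a are cis, which is exactly what the concerted thermal loss of sulfenic acid requires. Loss of methanol through the silyl enol ether and methanolysis of the C7 silyl ether (PPTS, MeOH) bring the sequence back to the route at 16.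

Step 2. Facial selectivity may be poor or turnover slow with the hindered, electron-rich aldehyde, and the acid stage may erode the configuration by ionisation of the benzylic C–O bond. The fallback replaces catalysis by an auxiliary and closes the ring without acid. It sets out from 2. The titanium enolate of 3-acetyl-(4R)-4-isopropyl-1,3-thiazolidine-2-thione (TiCl4, iPr2NEt, CH2Cl2, −78 °C) should add to 2 to give (3S)-3-[2,4-bis(tert-butyldimethylsilyloxy)phenyl]-3-hydroxy-1-[(4R)-4-isopropyl-2-thioxo-1,3-thiazolidin-3-yl]propan-1-one F3. The auxiliary antipode is chosen for the S carbinol, and the minor diastereomer is removed by chromatography. N,O-Dimethylhydroxylamine hydrochloride and imidazole displace the auxiliary to give (3S)-3-[2,4-bis(tert-butyldimethylsilyloxy)phenyl]-3-hydroxy-N-methoxy-N-methylpropanamide F4. Excess ethynylmagnesium bromide then gives (5S)-5-[2,4-bis(tert-butyldimethylsilyloxy)phenyl]-5-hydroxypent-1-yn-3-one F5. A 6-endo oxa-Michael cyclisation with catalytic AgOTf closes the ring and returns to the route at 5.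

Step 3. Bromination of ring B may compete, or a second bromine may be introduced. The fallback brominates a silyl enol ether, which reacts far faster than any aryl ether. It sets out from 2 and 3. A concerted cycloaddition is catalysed by the tetrafluoroborate of the trivalent chromium complex of N,N'-bis(3,5-di-tert-butylsalicylidene)-trans-cyclohexane-1,2-diamine, (salen)CrBF4, in the antipode that directs the diene to the Si face, with no acid treatment. It should give (2S)-2-[2,4-bis(tert-butyldimethylsilyloxy)phenyl]-6-methoxy-4-(trimethylsilyloxy)-3,6-dihydro-2H-pyran F6. NBS in THF at −78 °C should convert it into (6S)-6-[2,4-bis(tert-butyldimethylsilyloxy)phenyl]-3-bromo-2-methoxyoxan-4-one F7. Triethylamine at 0 °C then eliminates methanol (the C3 proton is α to the ketone and the methoxy group is β) and returns to the route at 6.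

Step 4. Over-alkylation, O-alkylation or a second alkylation at C2 in place of C4 may give inseparable mixtures. The fallback builds the ketone from a methyl ketone and a single alkylation. It sets out from 8 and commercial 6-methylhept-5-en-2-one. Condensation of this ketone with 1,1-dimethylhydrazine gives (E)-1,1-dimethyl-2-(6-methylhept-5-en-2-ylidene)hydrazine F8. Deprotonation at the methyl group with LiN(iPr)2 (THF, 0 °C) and alkylation with 8 give 2-(2,10-dimethylundeca-2,9-dien-6-ylidene)-1,1-dimethylhydrazine F9. Hydrolysis with aqueous oxalic acid in a two-phase system returns to the route at 10, bypassing 9.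

## Further compounds

F1 | step 9 | (2S)-2-[2,4-bis(tert-butyldimethylsilyloxy)phenyl]-5-(4-methylphenylsulfanyl)-2,3-dihydro-4H-pyran-4-one | Cc1ccc(SC2=CO[C@H](c3ccc(O[Si](C)(C)C(C)(C)C)cc3O[Si](C)(C)C(C)(C)C)CC2=O)cc1
F2 | step 9 | (2S)-2-[2,4-bis(tert-butyldimethylsilyloxy)phenyl]-5-(4-methylphenylsulfinyl)-2,3-dihydro-4H-pyran-4-one (mixture at sulfur) | Cc1ccc(S(=O)C2=CO[C@H](c3ccc(O[Si](C)(C)C(C)(C)C)cc3O[Si](C)(C)C(C)(C)C)CC2=O)cc1
F3 | step 2 | (3S)-3-[2,4-bis(tert-butyldimethylsilyloxy)phenyl]-3-hydroxy-1-[(4R)-4-isopropyl-2-thioxo-1,3-thiazolidin-3-yl]propan-1-one | CC(C)[C@@H]1CSC(=S)N1C(=O)C[C@H](O)c1ccc(O[Si](C)(C)C(C)(C)C)cc1O[Si](C)(C)C(C)(C)C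
F4 | step 2 | (3S)-3-[2,4-bis(tert-butyldimethylsilyloxy)phenyl]-3-hydroxy-N-methoxy-N-methylpropanamide | CON(C)C(=O)C[C@H](O)c1ccc(O[Si](C)(C)C(C)(C)C)cc1O[Si](C)(C)C(C)(C)C
F5 | step 2 | (5S)-5-[2,4-bis(tert-butyldimethylsilyloxy)phenyl]-5-hydroxypent-1-yn-3-one | C#CC(=O)C[C@H](O)c1ccc(O[Si](C)(C)C(C)(C)C)cc1O[Si](C)(C)C(C)(C)C
F6 | step 3 | (2S)-2-[2,4-bis(tert-butyldimethylsilyloxy)phenyl]-6-methoxy-4-(trimethylsilyloxy)-3,6-dihydro-2H-pyran (mixture at C6) | COC1C=C(O[Si](C)(C)C)C[C@@H](c2ccc(O[Si](C)(C)C(C)(C)C)cc2O[Si](C)(C)C(C)(C)C)O1
F7 | step 3 | (6S)-6-[2,4-bis(tert-butyldimethylsilyloxy)phenyl]-3-bromo-2-methoxyoxan-4-one (mixture at C2 and C3) | COC1O[C@H](c2ccc(O[Si](C)(C)C(C)(C)C)cc2O[Si](C)(C)C(C)(C)C)CC(=O)C1Br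
F8 | step 4 | (E)-1,1-dimethyl-2-(6-methylhept-5-en-2-ylidene)hydrazine | CC(C)=CCC/C(C)=N/N(C)C
F9 | step 4 | 2-(2,10-dimethylundeca-2,9-dien-6-ylidene)-1,1-dimethylhydrazine | CC(C)=CCCC(CCC=C(C)C)=NN(C)C
A1 | alternative 1 | 2,4-bis(3-methylbut-2-enyl)-3-(triisopropylsilyloxy)phenol | CC(C)=CCc1ccc(O)c(CC=C(C)C)c1O[Si](C(C)C)(C(C)C)C(C)C
A2 | alternative 1 | 4-diazo-7-methylocta-1,6-dien-3-one | C=CC(=O)C(=[N+]=[N-])CC=C(C)C
A3 | alternative 1 | triisopropyl(5-methylhex-4-en-1-ynyloxy)silane | CC(C)=CCC#CO[Si](C(C)C)(C(C)C)C(C)C
A4 | alternative 2 | (2S)-2-[2,4-bis(methoxymethoxy)phenyl]-7-hydroxy-6,8-bis(3-methylbut-2-enyl)chroman-4-one | CC(C)=CCc1cc2c(c(CC=C(C)C)c1O)O[C@H](c1ccc(OCOC)cc1OCOC)CC2=O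
A5 | alternative 2 | (2S)-2-[2,4-bis(methoxymethoxy)phenyl]-6,8-bis[(dimethylamino)methyl]-7-hydroxychroman-4-one | CN(C)Cc1cc2c(c(CN(C)C)c1O)O[C@H](c1ccc(OCOC)cc1OCOC)CC2=O
A6 | alternative 2 | 2-methylprop-1-enylboronic acid | CC(C)=CB(O)O
A7 | alternative 3 | (2S,4S)-7-(tert-butyldimethylsilyloxy)-2-[4-(tert-butyldimethylsilyloxy)-2-hydroxyphenyl]-4-methoxy-6,8-bis(3-methylbut-2-enyl)chromane | CC(C)=CCc1cc2c(c(CC=C(C)C)c1O[Si](C)(C)C(C)(C)C)O[C@H](c1ccc(O[Si](C)(C)C(C)(C)C)cc1O)C[C@@H]2OC
A8 | alternative 3 | 4-(tert-butyldimethylsilyloxy)-2-hydroxy-3,5-bis(3-methylbut-2-enyl)benzaldehyde | O=Cc1cc(CC=C(C)C)c(O[Si](C)(C)C(C)(C)C)c(CC=C(C)C)c1O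
A9 | alternative 3 | 5-(tert-butyldimethylsilyloxy)-2-ethenylphenol | C=Cc1ccc(O[Si](C)(C)C(C)(C)C)cc1O
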